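The data stem from a simulated flask on assumed constants; scatter was added.

Free monomer leaves slowly: in the dusk run, which is this very flask followed so far, it lost 0.0993 min⁻¹ of its charge between 2.50 min and 4.00 min, a fractional rate of 0.166 min⁻¹.

| flask | free monomer | transfer agent | initiator | remark | time |
|---|---|---|---|---|---|
| dusk | 20 mM | 0.60 mM | 40 µM | the very flask that is asked about, followed so far |  |
| flask | 20 mM | 0.600 mM | 40 µM |  | 10 min |

dusk run (percent of the free monomer charged)

| time / min | monomer in chains / % | free monomer / % |
|---|---|---|
| 0.667 | 4.8 | 93.9 |
| 1.00 | 6.5 | 90.4 |
| 1.33 | 12.1 | 84.7 |
| 1.50 | 10.7 | 79.5 |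
| 2.50 | 15.9 | 67.6 |
| 3.00 | 15.6 | 64.0 |
| 4.00 | 15.0 | 52.7 |

(each reading ± 1 percentage point)

1. when, up to 10 min, the flask holds most monomer in chains
2. the amount of monomer in chains, in percent of the free monomer charged, at that time
3. earliest time at which at least nineteen twentieths of that best amount are there, in min
4. latest time at which they still are, in min

- the numbers in the tables scatter by 1 percentage point (one standard deviation)

Over those readings monomer in chains stood near 15.5% of the charge. Now follow one molecule. A stock that stands is drained as fast as it is fed, so the fall divided by the stock gives 0.641 min⁻¹. That is the exit rate, the chance per minute that a molecule in chains leaves them, read here with the scatter of the readings. It is higher than the fractional rate of free monomer, so the chains hold a small stock that passes material on.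

Two chemists agree up to here and then part. The forecaster expects a slow use of transfer agent to soften the exit, and gives a top at 3.3 min with 15.7%, and a window from 2.3 min to 4.6 min. The sceptic answers that transfer agent is charged far above initiator: one agent per initiator would spend 6.67% of its charge. She therefore keeps the exit rate steady and stays with the forecast's earlier line, “It would be lost near 4.2 min”.

The simulation opens the window at 2.21 min, tops at 2.96 min with 16.9%, and shuts at 3.96 min, earlier than the forecast, with transfer agent at 96.9% of its charge at 5.00 min. The sceptic has the window. The forecaster's use of transfer agent does show in this flask, which holds 95.1% of its charge at 10.0 min, and it shows further in a neighbour flask charged with 0.10 mM of initiator, which holds 88.3% at that time.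

    free monomer + living end → monomer in chains + living end, rate k1*[living end]*[free monomer] (k = 110 M⁻¹ s⁻¹)
    monomer in chains → over-reaction product (k = 0.00760 s⁻¹)
    free monomer + initiator → spent initiator (k = 0.0620 M⁻¹ s⁻¹)
    monomer in chains ⇌ isomer of the product (K = 0.990, k = 0.00470 s⁻¹)
    free monomer + initiator → living end + monomer in chains (k = 1.30 M⁻¹ s⁻¹)
    living end + transfer agent → dead chain (kL = 4.50 M⁻¹ s⁻¹)

A molecule in chains stands at a fork: over-reaction product with a half-life of 1.5 min, isomer of the product with 2.5 min at 2.70 min. The first way is the faster and takes 61.8% of the leavers. At the exit rate of 0.641 min⁻¹, the top of this flask means free monomer falling by 0.108 min⁻¹. The neighbour flask charged with 0.10 mM of initiator tops at 29.5%, which at the same exit rate means a fall of 0.189 min⁻¹.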